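**Retrosynthetic overview**
1. Feature: the ten-membered ring is numbered C1 (isopropenyl), C2, C3/C4 epoxide (methyl on C4), C5 (angelate), C6, C7/C8 epoxide (methyl on C8), C9 (OH), C10 (senecioate). Both epoxides are cis, so they map onto a (3Z,7Z)-1,5-diene; the arc C8–C9–C10–C1–C2–C3 is the ring of α'-oxygenated (S)-carvone once a C3–C8 bond is drawn; O5 and O10 lie on the same face across the ring.
2. Key disconnection: C3=C4 and C7=C8 arise by thermal cleavage of the C3–C8 and C4–C7 bonds of a cyclohexanone-fused bicyclo[2.2.0]hexane (ring A: C3–C4–C7–C8, ring B: C4–C5–C6–C7). This tricycle comes from the enone–cyclobutene [2+2] photocycloaddition of cis-6-hydroxycarvone with (S)-2-methylcyclobut-2-enol.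
3. A free cis-anti-cis adduct of this kind opens through a chair diyl to an E,Z diene. The two partners are therefore joined beforehand by an O5–Si(iPr)2–O10 bridge, which makes the cycloaddition intramolecular and cis-syn-cis and holds the diyl in the folded boat that leads to the Z,Z diene.
4. Ring order: carvone ring (chiral pool) → rings A and B (photocycloaddition) → ten-membered ring (cycloreversion) → C7/C8 epoxide (directed by C9–OH) → C3/C4 epoxide (peracid, free C5–OH); the esters go on C10 and then on C5.

Key step: step 9

Assumption: 2-methylcyclobutanone is taken as a bought starting material (it is the α-methylation product of cyclobutanone).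
Convention: every intermediate carries the ring numbers given above; β is the face of the isopropenyl group when the ring is drawn flat and numbered clockwise, α the opposite face.

**Route**

Step 1
Reactants: 1 (S)-carvone
Product: 3 (5R,6R)-6-hydroxycarvone (hydroxyl trans to the isopropenyl group), via potassium dienolate 2 (not isolated)
Conditions: KN(SiMe3)2, THF, −78 °C; 2-(phenylsulfonyl)-3-phenyloxaziridine, −78 °C; AcOH
Reagents that add atoms: 2-(phenylsulfonyl)-3-phenyloxaziridine, O=S(=O)(c1ccccc1)N1OC1c1ccccc1
Why: Kinetic deprotonation at C10 (carvone C6) gives the cross-conjugated dienolate, and oxygen transfer from the oxaziridine (enolate hydroxylation of the Davis type) should occur on the face away from the neighbouring isopropenyl group, which sets the new centre trans to C1.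

Step 2
Reactants: 3 (5R,6R)-6-hydroxycarvone
Product: 4 (5R,6S)-6-(4-nitrobenzoyloxy)carvone (ester cis to the isopropenyl group)
Conditions: 4-O2NC6H4CO2H, PPh3, DIAD, THF, 0 °C to rt
Reagents that add atoms: 4-nitrobenzoic acid, O=C(O)c1ccc(cc1)[N+](=O)[O-]
Why: Mitsunobu reaction, in which the carboxylate displaces the oxyphosphonium group with inversion at the carbonyl-activated carbon, so that the C10 oxygen ends up cis to the isopropenyl group as the target requires.

Step 3
Reactants: 4 (5R,6S)-6-(4-nitrobenzoyloxy)carvone
Product: 5 (5R,6S)-6-hydroxycarvone (hydroxyl cis to the isopropenyl group)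
Conditions: K2CO3 (0.2 equiv), MeOH, −10 °C; AcOH
Reagents that add atoms: none
Why: Base-catalysed transesterification of the electron-poor aryl ester is fast at low temperature, so the α-ketol should be freed before the C10 hydrogen can exchange and the cis configuration is kept.

Step 4
Reactants: 6 2-methylcyclobutanone
Product: 7 1-methyl-2-(trimethylsilyloxy)cyclobut-1-ene
Conditions: Me3SiCl, NaI, Et3N, MeCN, rt
Reagents that add atoms: chlorotrimethylsilane, C[Si](C)(C)Cl
Why: Silyl enol ether formation under equilibrating conditions (iodotrimethylsilane formed in situ, amine base) gives the more substituted enol ether, so that the next step functionalises the methyl-bearing α-carbon.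

Step 5
Reactants: 7 1-methyl-2-(trimethylsilyloxy)cyclobut-1-ene
Product: 8 2-methylcyclobut-2-en-1-one
Conditions: Pd(OAc)2 (1.05 equiv), MeCN, rt; kept as a cold solution
Reagents that add atoms: none
Why: Saegusa–Ito oxidation, in which the palladium enolate bound at the methyl-bearing carbon undergoes syn β-hydride elimination towards the ring CH2 to give the endocyclic enone at a temperature well below that of cyclobutenone ring opening.

Step 6
Reactants: 8 2-methylcyclobut-2-en-1-one
Product: 9 (S)-2-methylcyclobut-2-en-1-ol
Conditions: (R)-2-methyl-CBS-oxazaborolidine (10 mol %), catecholborane, toluene, −78 °C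
Reagents that add atoms: none
Why: Corey–Bakshi–Shibata reduction, in which the oxazaborolidine binds the carbonyl anti to the larger alkenyl arm and delivers hydride 1,2 to one face, which should give the (S)-alcohol that becomes C5.

Step 7
Reactants: 5 (5R,6S)-6-hydroxycarvone; 9 (S)-2-methylcyclobut-2-en-1-ol
Product: 11 mixed diisopropylsilyl acetal joining O10 of 5 to O5 of 9, via chlorosilane 10 (not isolated)
Conditions: 5, iPr2SiCl2 (4 equiv), imidazole, CH2Cl2, 0 °C; excess silane removed in vacuo; then 9, imidazole, DMF, rt
Reagents that add atoms: dichlorodiisopropylsilane, CC(C)[Si](Cl)(Cl)C(C)C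
Why: Stepwise silyl ether formation at silicon (the excess of dichlorosilane stops at the monochloride, and the second alcohol then displaces the remaining chloride) touches no stereocentre, lets the cyclobutenol be used in equimolar amount, and allows the diastereomer from the minor enantiomer of 9 to be removed.

Step 8
Reactants: 11 mixed diisopropylsilyl acetal
Product: 12 silicon-bridged cis-syn-cis photoadduct
Conditions: hν (366 nm), degassed CH2Cl2 (3 mM), −20 °C
Reagents that add atoms: none
Why: Intramolecular enone–alkene [2+2] photocycloaddition through the triplet enone and a 1,4-biradical, in which the usual head-to-tail preference (more substituted alkene carbon to the β-carbon, no bond between the two methyl-bearing carbons) gives the C3–C4 and C7–C8 bonds, while the one-silicon bridge can span O5 and O10 only if the cyclobutene lies folded over the enone face that carries the axial C10 oxygen, which sets C3, C4, C7 and C8 as the cis-syn-cis isomer with O5 endo and keeps the equatorial isopropenyl group out of reach of the enone.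

Step 9
Reactants: 12 silicon-bridged cis-syn-cis photoadduct
Product: 13 silicon-bridged (3Z,7Z)-cyclodecadien-9-one
Conditions: degassed 1,2-dichlorobenzene (5 mM), BHT (cat.), silylated glass, 170 °C
Reagents that add atoms: none
Why: Homolysis of the strained C4–C7 bond common to rings A and B gives a cyclohexane-1,4-diyl (radicals at C4 and C7), and β-scission of the C3–C8 bond shared with the cyclohexanone then forms C3=C4 and C7=C8, a stepwise formal retro-[2+2]. The closest known reaction type is the thermal half of photo-thermal olefin metathesis, in which cyclohexenone–cyclobutene photoadducts open to cyclodeca-1,5-dienes. The ten-membered ring is therefore not closed end to end but uncovered by ring expansion (the six-membered ring and ring A merge when their common bond breaks), while the two nine-membered rings that run through the silicon bridge stay intact. No stereocentre is formed: C1, C5 and C10 are untouched and the four photochemically made centres become sp2. The step needs both new alkenes Z: free cis-anti-cis adducts open through a chair diyl to E,Z dienes that then Cope-rearrange, whereas here the O5–Si–O10 bridge can span the two oxygens only while the diyl stays folded in the syn-boat, in which C2/C5 and C6/C9 are eclipsed, so scission should give the Z,Z diene, whose own Cope rearrangement would need a boat. It also needs scission of C3–C8 rather than C5–C6, which is secured by the more substituted (tertiary–quaternary) bond and by the conjugated C7=C8–C9 enone that its cleavage releases.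

Step 10
Reactants: 13 silicon-bridged (3Z,7Z)-cyclodecadien-9-one
Product: 14 silicon-bridged (3Z,7Z)-dien-9β-ol
Conditions: NaBH4, CeCl3·7H2O, MeOH–THF, −78 °C
Reagents that add atoms: none
Why: Luche 1,2-reduction of the enone, in which hydride should add anti to the C10–O bond (Felkin–Anh control, the silyl acetal oxygen does not chelate) and from the side of the carbonyl turned away from the silicon bridge, which gives the C9 hydroxyl cis to the C10 oxygen.

Step 11
Reactants: 14 silicon-bridged (3Z,7Z)-dien-9β-ol
Product: 15 silicon-bridged 7,8β-epoxy-9β-ol
Conditions: VO(acac)2 (5 mol %), t-BuOOH (in decane), CH2Cl2, 0 °C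
Reagents that add atoms: tert-butyl hydroperoxide, CC(C)(C)OO
Why: Hydroxyl-directed epoxidation with VO(acac)2 and t-BuOOH, in which the vanadium alkoxide of the C9 hydroxyl delivers oxygen to the adjacent C7=C8 bond on the face of that hydroxyl, the cis outcome typical of medium-ring Z-cycloalkenols and of allylic alcohols with a substituent on the nearer alkene carbon, whereas C3=C4 (no free hydroxyl) and the isopropenyl group are not activated.

Step 12
Reactants: 15 silicon-bridged 7,8β-epoxy-9β-ol
Product: 16 (3Z)-7,8β-epoxy-5β,9β,10β-triol
Conditions: Bu4NF, AcOH (1:1), THF, 0 °C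
Reagents that add atoms: none
Why: Fluoride-induced cleavage of both Si–O bonds of the silyl acetal under buffered conditions, which should leave the epoxy alcohol untouched because neither a free alkoxide nor a strong acid is present.

Step 13
Reactants: 16 (3Z)-7,8β-epoxy-5β,9β,10β-triol
Product: 17 10-O-senecioyl derivative of 16
Conditions: Me2SnCl2 (10 mol %), K2CO3, 3-methylbut-2-enoyl chloride (1.05 equiv), THF, 0 °C
Reagents that add atoms: 3-methylbut-2-enoyl chloride, CC(C)=CC(=O)Cl
Why: Tin-catalysed monoacylation of a 1,2-diol, in which the dimethylstannylene acetal can form only across the cis C9/C10 diol and is acylated at the less hindered C10 oxygen (the C9 oxygen sits next to the fully substituted epoxide carbon C8), so that the isolated C5 hydroxyl stays free and the C10 hydroxyl is capped before the C3/C4 epoxide, which it could open across the ring, is made.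

Step 14
Reactants: 17 10-O-senecioyl derivative of 16
Product: 18 3,4α:7,8β-bis-epoxide with free 5β- and 9β-hydroxyls
Conditions: mCPBA (1.05 equiv), NaHCO3, CH2Cl2, −20 to 0 °C
Reagents that add atoms: 3-chloroperoxybenzoic acid, O=C(OO)c1cccc(Cl)c1
Why: Peracid (Prilezhaev) epoxidation, in which the trisubstituted C3=C4 bond next to the free C5 hydroxyl should react ahead of the 1,1-disubstituted isopropenyl group and the electron-poor senecioate bond, and attack on the exposed face of the Z-cycloalkenol places the oxygen trans to the C5 hydroxyl, the outcome typical of peracid epoxidation of medium-ring allylic alcohols and of allylic alcohols under allylic 1,3-strain.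

Step 15
Reactants: 18 3,4α:7,8β-bis-epoxide with free 5β- and 9β-hydroxyls
Product: 19 CNP0320216.1 (target)
Conditions: angelic acid, 2,4,6-Cl3C6H2COCl, Et3N, toluene, rt; then 18, 75 °C
Reagents that add atoms: angelic acid, C/C=C(/C)C(=O)O
Why: Yamaguchi esterification through the preformed mixed anhydride without a nucleophilic catalyst, which should acylate the C5 hydroxyl (one unbranched neighbour, C6) in preference to the C9 hydroxyl wedged between C8 and the acylated C10, and should avoid the Z-to-E isomerisation of the angeloyl group that nucleophilic catalysts cause.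

**Compound list**
1 | (S)-carvone | C=C(C)[C@H]1CC=C(C)C(=O)C1 | starting material
2 | potassium dienolate of 1 (enolised towards carvone C6) | C=C(C)[C@H]1CC=C(C)C([O-])=C1.[K+] | intermediate
3 | (5R,6R)-6-hydroxycarvone (trans) | C=C(C)[C@H]1CC=C(C)C(=O)[C@@H]1O | intermediate
4 | (5R,6S)-6-(4-nitrobenzoyloxy)carvone (cis) | C=C(C)[C@H]1CC=C(C)C(=O)[C@H]1OC(=O)c1ccc(cc1)[N+](=O)[O-] | intermediate
5 | (5R,6S)-6-hydroxycarvone (cis) | C=C(C)[C@H]1CC=C(C)C(=O)[C@H]1O | intermediate
6 | 2-methylcyclobutanone (racemic) | CC1CCC1=O | starting material
7 | 1-methyl-2-(trimethylsilyloxy)cyclobut-1-ene | CC1=C(O[Si](C)(C)C)CC1 | intermediate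
8 | 2-methylcyclobut-2-en-1-one | CC1=CCC1=O | intermediate
9 | (S)-2-methylcyclobut-2-en-1-ol | CC1=CC[C@@H]1O | intermediate
10 | chlorodiisopropylsilyl ether of 5 | C=C(C)[C@H]1CC=C(C)C(=O)[C@H]1O[Si](Cl)(C(C)C)C(C)C | intermediate
11 | mixed diisopropylsilyl acetal: Si(iPr)2 joins O10 of cis-hydroxycarvone 5 to O5 of cyclobutenol 9 | C=C(C)[C@H]1CC=C(C)C(=O)[C@H]1O[Si](C(C)C)(C(C)C)O[C@H]1CC=C1C | intermediate
12 | silicon-bridged cis-syn-cis photoadduct: cyclohexanone (C8–C9–C10–C1–C2–C3) cis-fused at C3–C8 to cyclobutane A (C3–C4–C7–C8) on its β face, ring A cis-fused at C4–C7 to cyclobutane B (C4–C5–C6–C7), ring B folded back over the six-membered ring, O5 endo and joined to O10 by Si(iPr)2, methyls on C4 and C8, isopropenyl on C1 | C=C(C)[C@H]1C[C@H]2[C@@]3(C)[C@H]4O[Si](C(C)C)(C(C)C)O[C@@H]1C(=O)[C@]2(C)[C@@H]3C4 | intermediate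
13 | silicon-bridged (3Z,7Z)-1β-isopropenyl-4,8-dimethylcyclodeca-3,7-dien-9-one, O5β and O10β joined by Si(iPr)2 | C=C(C)[C@H]1C/C=C(C)\[C@H]2O[Si](C(C)C)(C(C)C)O[C@@H]1C(=O)/C(C)=C\C2 | intermediate
14 | 9β-alcohol of 13 | C=C(C)[C@H]1C/C=C(C)\[C@H]2O[Si](C(C)C)(C(C)C)O[C@@H]1[C@H](O)/C(C)=C\C2 | intermediate
15 | 7,8β-epoxide of 14 | C=C(C)[C@H]1C/C=C(C)\[C@H]2O[Si](C(C)C)(C(C)C)O[C@@H]1[C@H](O)[C@]3(C)O[C@@H]3C2 | intermediate
16 | (3Z)-7,8β-epoxy-1β-isopropenyl-4,8-dimethylcyclodec-3-ene-5β,9β,10β-triol | C=C(C)[C@H]1C/C=C(C)\[C@@H](O)C[C@H]2O[C@@]2(C)[C@@H](O)[C@H]1O | intermediate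
17 | 10-O-(3-methylbut-2-enoyl) derivative of 16 | C=C(C)[C@H]1C/C=C(C)\[C@@H](O)C[C@H]2O[C@@]2(C)[C@@H](O)[C@H]1OC(=O)C=C(C)C | intermediate
18 | 3,4α:7,8β-bis-epoxide of 17 (free 5β- and 9β-hydroxyls) | C=C(C)[C@H]1C[C@@H]2O[C@]2(C)[C@@H](O)C[C@H]2O[C@@]2(C)[C@@H](O)[C@H]1OC(=O)C=C(C)C | intermediate
19 | CNP0320216.1: 5-O-angeloyl derivative of 18 | C=C(C)[C@H]1C[C@@H]2O[C@]2(C)[C@@H](OC(=O)/C(C)=C\C)C[C@H]2O[C@@]2(C)[C@@H](O)[C@H]1OC(=O)C=C(C)C | target

**Step count and risks**

Total steps: 15. Longest linear sequence: 12 steps (steps 1–3 and 7–15, from (S)-carvone).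

The three steps most likely to fail:

Step 9. Part of the diyl may leave the bridge-imposed boat for the one chair that keeps the bridge within reach. This would put an E geometry on the C7=C8 enone, and that E,Z isomer could then be lost by Cope rearrangement during prolonged heating. The fallback sets out from 12 and comes back at 13. The cleavage is run as a short-contact flash vacuum thermolysis, which leaves no time for a Cope rearrangement, and the geometry is then set by equilibration instead of by the cleavage itself. The silicon-bridged (3Z,7E)-dienone F1 present in the pyrolysate is treated with catalytic PhSH and Et3N in THF at rt, so that reversible conjugate addition of thiolate at C7 allows rotation about C7–C8. The E enone is strained inside the nine-membered ring closed by the silicon bridge, so the mixture should converge on 13.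

Step 8. Ring closure within the nine-membered tether may be too slow to compete with decay of the enone triplet, so that reversion of the biradical, closure onto the isopropenyl group or head-to-head addition takes over. The fallback sets out from 5 and 9 and comes back at 12. The two alcohols are joined through the longer and more flexible linker from iPr2Si(Cl)OSi(Cl)iPr2 and imidazole to give the disiloxane-linked hydroxycarvone–cyclobutenol F2. Irradiation as in step 8 should give the disiloxane-bridged photoadduct F3. Bu4NF/AcOH then frees the syn photoadduct diol F4, whose two hydroxyls face each other in the fold, and iPr2Si(OTf)2 with 2,6-lutidine closes the one-silicon bridge to give 12.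

Step 15. Under the forcing conditions, acylation of the C9 hydroxyl may compete, or the angeloyl unit may isomerise to the tigloyl unit. The fallback sets out from 18 and comes back at 19. The Z-enoate is built on the molecule instead of being transferred. Alcohol 18 is esterified at C5 with the small, reactive 2-[bis(2,2,2-trifluoroethoxy)phosphoryl]propanoic acid (EDC, DMAP, CH2Cl2, 0 °C) to give the C5 phosphonopropanoate F5. A Still–Gennari olefination with acetaldehyde (K2CO3, 18-crown-6, toluene, −20 °C) should then form the (Z)-2-methylbut-2-enoate under kinetic control, which is 19.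

**Further compounds**
F1 | step 9 | silicon-bridged (3Z,7E)-dienone (C7=C8 isomer of 13) | C=C(C)[C@H]1C/C=C(C)\[C@H]2O[Si](C(C)C)(C(C)C)O[C@@H]1C(=O)/C(C)=C/C2
F2 | step 8 | disiloxane-linked hydroxycarvone–cyclobutenol | C=C(C)[C@H]1CC=C(C)C(=O)[C@H]1O[Si](C(C)C)(C(C)C)O[Si](C(C)C)(C(C)C)O[C@H]1CC=C1C
F3 | step 8 | disiloxane-bridged cis-syn-cis photoadduct | C=C(C)[C@H]1C[C@H]2[C@@]3(C)[C@H]4O[Si](C(C)C)(C(C)C)O[Si](C(C)C)(C(C)C)O[C@@H]1C(=O)[C@]2(C)[C@@H]3C4
F4 | step 8 | syn photoadduct diol (free 5- and 10-hydroxyls) | C=C(C)[C@H]1C[C@H]2[C@@]3(C)[C@@H](O)C[C@H]3[C@@]2(C)C(=O)[C@H]1O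
F5 | step 15 | C5 2-[bis(2,2,2-trifluoroethoxy)phosphoryl]propanoate of 18 (mixture at the phosphonate-bearing carbon) | C=C(C)[C@H]1C[C@@H]2O[C@]2(C)[C@@H](OC(=O)C(C)P(=O)(OCC(F)(F)F)OCC(F)(F)F)C[C@H]2O[C@@]2(C)[C@@H](O)[C@H]1OC(=O)C=C(C)C
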